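**Retrosynthetic overview**

1. Feature: in the six-membered quinone ring (C1=O, C2–OH, C3–hexadecyl C1′–C16′, C4=O, C5–OMe, C6–H) the hydroxyl oxygen O2 sits ortho to the chain-bearing C3. O2–C2–C3–C1′ plus C2′ can therefore be closed to a five-membered furan, so O2 can carry C2′–C16′ as a pentadecanoyl ester and hand it to C1′.
2. 19 ⇐ acetate hydrolysis and CAN oxidation of the para C1/C4 dimethoxy pair ⇐ aryl acetate 17 ⇐ hydrogenation and acetylation ⇐ ortho-alkenylphenol 15 ⇐ reductive cleavage of the furan O–C2′ bond of benzofuran 13.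
3. 13 ⇐ intramolecular ester Wittig reaction (forms C1′=C2′ and closes the furan) ⇐ acyloxybenzylphosphonium salt 10 ⇐ pentadecanoyl chloride 9 + hydroxybenzylphosphonium salt 8.
4. 8 ⇐ triphenylphosphine hydrobromide 7 + salicyl alcohol 6 ⇐ aldehyde 5 ⇐ ortho-formylation of 2,4,5-trimethoxyphenol 3 ⇐ Dakin oxidation of asaraldehyde 1.
5. Ring order: the benzene ring is bought; the furan ring is closed in step 6 and opened again in step 7; the quinone is unveiled in step 10.

Key step: step 6

Remark: the target has no stereocentre and is achiral, so the request for a single enantiomer imposes no requirement; the geometry of the transient alkene in 15 and 16 is erased in step 9.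

**Route**

Step 1
Reactants: 1 2,4,5-trimethoxybenzaldehyde (asaraldehyde)
Product: 3 2,4,5-trimethoxyphenol, via aryl formate 2 (not isolated)
Conditions: 30% H2O2 (1.3 equiv), cat. H2SO4, MeOH, rt
Reagents that add atoms: hydrogen peroxide, OO
Why: Dakin-type (Baeyer–Villiger) oxidation in which the electron-rich aryl group migrates to oxygen to give formate 2, which acidic methanol cleaves in situ to the phenol.

Step 2
Reactants: 3 2,4,5-trimethoxyphenol
Product: 5 2-hydroxy-3,5,6-trimethoxybenzaldehyde, via magnesium salicyl alkoxide 4 (not isolated)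
Conditions: MgCl2 (1.5 equiv), Et3N (3.75 equiv), (CH2O)n (7 equiv), MeCN, reflux; then 1 M HCl
Reagents that add atoms: paraformaldehyde (as formaldehyde), C=O
Why: Casnati–Skattebøl ortho-formylation, in which the magnesium phenoxide delivers formaldehyde only to the one free ortho carbon and a second formaldehyde oxidises the resulting alkoxide 4 by hydride transfer, leaving the CH between two methoxyls (meta to OH) untouched.

Step 3
Reactants: 5 2-hydroxy-3,5,6-trimethoxybenzaldehyde
Product: 6 2-(hydroxymethyl)-3,4,6-trimethoxyphenol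
Conditions: NaBH4, MeOH/THF, 0 °C; sat. NH4Cl; used without storage
Reagents that add atoms: none
Why: Borohydride reduction of an aryl aldehyde to the benzylic alcohol, with a near-neutral quench to avoid acid-induced ortho-quinone methide formation.

Step 4
Reactants: 6 2-(hydroxymethyl)-3,4,6-trimethoxyphenol; 7 triphenylphosphine hydrobromide
Product: 8 (2-hydroxy-3,5,6-trimethoxybenzyl)triphenylphosphonium bromide
Conditions: MeCN, reflux
Reagents that add atoms: none
Why: Acid-mediated ionisation of the electron-rich ortho-hydroxybenzyl alcohol (benzylic cation/ortho-quinone methide) and capture by triphenylphosphine, the standard preparation of salicylphosphonium salts.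

Step 5
Reactants: 8 (2-hydroxy-3,5,6-trimethoxybenzyl)triphenylphosphonium bromide; 9 pentadecanoyl chloride
Product: 10 [3,5,6-trimethoxy-2-(pentadecanoyloxy)benzyl]triphenylphosphonium bromide
Conditions: pyridine (1.5 equiv), CH2Cl2, 0 °C to rt; precipitation with Et2O
Reagents that add atoms: none
Why: O-acylation of the phenol by an acid chloride with pyridine, a base too weak to deprotonate the P–CH2 group, so the ester salt can be isolated before any Wittig chemistry starts.

Step 6
Reactants: 10 [3,5,6-trimethoxy-2-(pentadecanoyloxy)benzyl]triphenylphosphonium bromide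
Product: 13 4,5,7-trimethoxy-2-tetradecylbenzofuran, via phosphonium ylide 11 (not isolated), via oxaphosphetane 12 (not isolated)
Conditions: Et3N (3 equiv), toluene, reflux
Reagents that add atoms: none
Why: Triethylamine reversibly deprotonates the benzylic P–CH2 to ylide 11, whose carbanion adds to the ester carbonyl held ortho to it; the betaine closes to oxaphosphetane 12, which expels triphenylphosphine oxide and leaves the C1′=C2′ double bond. The closest known reaction is the intramolecular ester Wittig synthesis of 2-substituted benzofurans from ortho-acyloxybenzylphosphonium salts. The furan ring closes by 5-exo-trig attack of the ylide carbon C1′ on the ester C=O (ring atoms C1′, C3, C2, O2, C2′), the O2–C2′ bond being already present as the ester C–O bond. No stereocentre is created and the new alkene is endocyclic, so its geometry is fixed. The step needs only chemoselectivity for the neighbouring ester over intermolecular acyl transfer, which the ortho tether and the absence of free acid chloride (no 3-acylation) secure.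

Step 7
Reactants: 13 4,5,7-trimethoxy-2-tetradecylbenzofuran
Product: 15 (E)-2-(hexadec-1-en-1-yl)-3,4,6-trimethoxyphenol, via dilithio vinyl phenoxide 14 (not isolated)
Conditions: Li powder (excess), DTBB (10 mol%), THF, 0 °C; then H2O, sat. NH4Cl work-up under argon
Reagents that add atoms: none
Why: Arene-catalysed lithiation, in which electron transfer from the DTBB radical anion to the benzofuran π-system cleaves the vinylic O–C2′ bond (known for benzofurans) to give lithium phenoxide/vinyllithium 14, protonated on quench; the aryl methyl ethers should be cleaved much more slowly at 0 °C.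

Step 8
Reactants: 15 (E)-2-(hexadec-1-en-1-yl)-3,4,6-trimethoxyphenol
Product: 16 (E)-2-(hexadec-1-en-1-yl)-3,4,6-trimethoxyphenyl acetate
Conditions: Ac2O, pyridine, cat. DMAP, CH2Cl2, 0 °C to rt
Reagents that add atoms: acetic anhydride, CC(=O)OC(C)=O
Why: Standard acetylation of the single free phenol, which protects the air-sensitive para-methoxyphenol, stops acid-induced re-cyclisation onto the alkene and marks O2 for the later oxidation.

Step 9
Reactants: 16 (E)-2-(hexadec-1-en-1-yl)-3,4,6-trimethoxyphenyl acetate
Product: 17 2-hexadecyl-3,4,6-trimethoxyphenyl acetate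
Conditions: H2 (1 atm), 10% Pd/C, EtOAc, rt
Reagents that add atoms: none
Why: Catalytic hydrogenation of a styrenic double bond, with aryl acetate and aryl methyl ethers inert under these conditions.

Step 10
Reactants: 17 2-hexadecyl-3,4,6-trimethoxyphenyl acetate
Product: 18 2-hexadecyl-4-methoxy-3,6-dioxocyclohexa-1,4-dien-1-yl acetate (2-acetoxy-3-hexadecyl-5-methoxy-1,4-benzoquinone)
Conditions: CAN (2.5 equiv), MeCN/H2O 2:1, 0 °C
Reagents that add atoms: water, O
Why: CAN oxidative demethylation of a para-dimethoxyarene to the para-quinone: the methoxyls at C3 and C6 of 17 are the only para-related ether pair, the acetoxy oxygen is deactivated, and water adds at the two ipso carbons with loss of two methanol.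

Step 11
Reactants: 18 2-hexadecyl-4-methoxy-3,6-dioxocyclohexa-1,4-dien-1-yl acetate
Product: 19 3-hexadecyl-2-hydroxy-5-methoxy-1,4-benzoquinone (target)
Conditions: LiOH (2.2 equiv), THF/H2O, 0 °C, short contact; then cold 1 M HCl
Reagents that add atoms: none
Why: Hydrolysis of a vinylogous mixed anhydride, where hydroxide attacks the acetyl carbonyl far faster than the vinylogous ester at C5 and the hydroxyquinone anion formed resists further attack until acidification releases the target.

**Compound list**

1 | 2,4,5-trimethoxybenzaldehyde (asaraldehyde) | COc1cc(OC)c(C=O)cc1OC | starting material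
2 | 2,4,5-trimethoxyphenyl formate | COc1cc(OC)c(OC=O)cc1OC | intermediate
3 | 2,4,5-trimethoxyphenol | COc1cc(OC)c(O)cc1OC | intermediate
4 | chloromagnesium 2-(hydroxymethyl)-3,4,6-trimethoxyphenoxide | COc1cc(OC)c(OC)c(CO)c1[O-].[Mg+2].[Cl-] | intermediate
5 | 2-hydroxy-3,5,6-trimethoxybenzaldehyde | COc1cc(OC)c(OC)c(C=O)c1O | intermediate
6 | 2-(hydroxymethyl)-3,4,6-trimethoxyphenol | COc1cc(OC)c(OC)c(CO)c1O | intermediate
7 | triphenylphosphine hydrobromide (commercial) | [Br-].[PH+](c1ccccc1)(c1ccccc1)c1ccccc1 | starting material
8 | (2-hydroxy-3,5,6-trimethoxybenzyl)triphenylphosphonium bromide | COc1cc(OC)c(OC)c(C[P+](c2ccccc2)(c2ccccc2)c2ccccc2)c1O.[Br-] | intermediate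
9 | pentadecanoyl chloride (commercial) | CCCCCCCCCCCCCCC(=O)Cl | starting material
10 | [3,5,6-trimethoxy-2-(pentadecanoyloxy)benzyl]triphenylphosphonium bromide | CCCCCCCCCCCCCCC(=O)Oc1c(OC)cc(OC)c(OC)c1C[P+](c1ccccc1)(c1ccccc1)c1ccccc1.[Br-] | intermediate
11 | [3,5,6-trimethoxy-2-(pentadecanoyloxy)benzylidene]triphenylphosphorane | CCCCCCCCCCCCCCC(=O)Oc1c(OC)cc(OC)c(OC)c1C=P(c1ccccc1)(c1ccccc1)c1ccccc1 | intermediate
12 | oxaphosphetane fused to the 2,3-dihydrobenzofuran (P on C3, O–P bridge to C2, tetradecyl on C2) | CCCCCCCCCCCCCCC12Oc3c(OC)cc(OC)c(OC)c3C1P(c1ccccc1)(c1ccccc1)(c1ccccc1)O2 | intermediate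
13 | 4,5,7-trimethoxy-2-tetradecylbenzofuran | CCCCCCCCCCCCCCc1cc2c(OC)c(OC)cc(OC)c2o1 | intermediate
14 | lithium 2-[(E)-2-lithiohexadec-1-en-1-yl]-3,4,6-trimethoxyphenoxide (Li cis to aryl) | [Li]/C(CCCCCCCCCCCCCC)=C\c1c(O[Li])c(OC)cc(OC)c1OC | intermediate
15 | (E)-2-(hexadec-1-en-1-yl)-3,4,6-trimethoxyphenol | CCCCCCCCCCCCCC/C=C/c1c(O)c(OC)cc(OC)c1OC | intermediate
16 | (E)-2-(hexadec-1-en-1-yl)-3,4,6-trimethoxyphenyl acetate | CCCCCCCCCCCCCC/C=C/c1c(OC(C)=O)c(OC)cc(OC)c1OC | intermediate
17 | 2-hexadecyl-3,4,6-trimethoxyphenyl acetate | CCCCCCCCCCCCCCCCc1c(OC(C)=O)c(OC)cc(OC)c1OC | intermediate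
18 | 2-hexadecyl-4-methoxy-3,6-dioxocyclohexa-1,4-dien-1-yl acetate | CCCCCCCCCCCCCCCCC1=C(OC(C)=O)C(=O)C=C(OC)C1=O | intermediate
19 | 3-hexadecyl-2-hydroxy-5-methoxy-1,4-benzoquinone | CCCCCCCCCCCCCCCCC1=C(O)C(=O)C=C(OC)C1=O | target

**Step count**

Total steps: 11. Longest linear sequence: 11 steps (1 to 19).

**Steps most likely to fail**

Step 7 (reductive opening of the furan). Electron transfer may be unselective: the electron-rich, 2-alkylated benzofuran accepts electrons reluctantly, so reductive O-demethylation of the three aryl methyl ethers or reduction of the benzene ring could compete with cleavage of the O–C2′ bond. The fallback opens the ring by anionic β-elimination and uses no reducing metal. It sets out from 13. NBS in MeCN at 0 °C should brominate the enol-ether carbon C3 to give 3-bromo-4,5,7-trimethoxy-2-tetradecylbenzofuran F1. Bromine–lithium exchange with t-BuLi (2 equiv, THF, −78 °C) should give 3-lithio-4,5,7-trimethoxy-2-tetradecylbenzofuran F2. On warming, F2 should expel the β-phenoxide to give lithium 2-(hexadec-1-yn-1-yl)-3,4,6-trimethoxyphenoxide F3. Quenching in the same flask with acetic anhydride should give 2-(hexadec-1-yn-1-yl)-3,4,6-trimethoxyphenyl acetate F4; the acetate blocks re-closure to the benzofuran. Hydrogenation of F4 under the conditions of step 9 returns to the route at 17.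

Step 6 (key step). Ylide formation at the benzylic carbon, which is flanked by two ortho oxygen substituents on a very electron-rich ring, may be slow, so that ester cleavage or loss of triphenylphosphine through an ortho-quinone methide pathway takes over. The fallback gives up the temporary ring and forms the C1′=C2′ bond intermolecularly. It sets out from aldehyde 5. Pentadecylidenetriphenylphosphorane F5 is generated from commercial pentadecyltriphenylphosphonium bromide (1.3 equiv) with KHMDS (2.4 equiv, the extra base deprotonating the phenol) in THF at −78 °C to rt. Wittig olefination of 5 with F5 should give (Z)-2-(hexadec-1-en-1-yl)-3,4,6-trimethoxyphenol F6. Acetylation as in step 8 should give (Z)-2-(hexadec-1-en-1-yl)-3,4,6-trimethoxyphenyl acetate F7, and hydrogenation as in step 9 returns to the route at 17.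

Step 10 (CAN oxidation). Oxidation may proceed through the wrong oxygen pair: ortho-quinone formation from the adjacent methoxyls at C3/C4 of 17, or loss of the acetate under the acidic aqueous conditions followed by oxidation through the phenol oxygen, would give mixtures. The fallback oxidises through the phenol deliberately and differentiates the methoxyls afterwards. It sets out from 17. K2CO3 in MeOH should give 2-hexadecyl-3,4,6-trimethoxyphenol F8. Oxidation of this para-methoxyphenol with PhI(OAc)2 in aqueous MeCN at 0 °C should give 3-hexadecyl-2,5-dimethoxy-1,4-benzoquinone F9. Acid hydrolysis (70% HClO4, dioxane, rt) is expected to cleave preferentially the methoxyl flanked by the alkyl chain, which is twisted out of conjugation, and so returns to the route at 19.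

**Further compounds**

F1 | step 7 | 3-bromo-4,5,7-trimethoxy-2-tetradecylbenzofuran | CCCCCCCCCCCCCCc1oc2c(OC)cc(OC)c(OC)c2c1Br
F2 | step 7 | 3-lithio-4,5,7-trimethoxy-2-tetradecylbenzofuran | CCCCCCCCCCCCCCc1oc2c(OC)cc(OC)c(OC)c2c1[Li]
F3 | step 7 | lithium 2-(hexadec-1-yn-1-yl)-3,4,6-trimethoxyphenoxide | CCCCCCCCCCCCCCC#Cc1c(O[Li])c(OC)cc(OC)c1OC
F4 | step 7 | 2-(hexadec-1-yn-1-yl)-3,4,6-trimethoxyphenyl acetate | CCCCCCCCCCCCCCC#Cc1c(OC(C)=O)c(OC)cc(OC)c1OC
F5 | step 6 | pentadecylidenetriphenylphosphorane | CCCCCCCCCCCCCCC=P(c1ccccc1)(c1ccccc1)c1ccccc1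
F6 | step 6 | (Z)-2-(hexadec-1-en-1-yl)-3,4,6-trimethoxyphenol | CCCCCCCCCCCCCC/C=C\c1c(O)c(OC)cc(OC)c1OC
F7 | step 6 | (Z)-2-(hexadec-1-en-1-yl)-3,4,6-trimethoxyphenyl acetate | CCCCCCCCCCCCCC/C=C\c1c(OC(C)=O)c(OC)cc(OC)c1OC
F8 | step 10 | 2-hexadecyl-3,4,6-trimethoxyphenol | CCCCCCCCCCCCCCCCc1c(O)c(OC)cc(OC)c1OC
F9 | step 10 | 3-hexadecyl-2,5-dimethoxy-1,4-benzoquinone | CCCCCCCCCCCCCCCCC1=C(OC)C(=O)C=C(OC)C1=O
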